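**Plan**

1. Ring A is the butenolide (O1, C2 carbonyl, C3 methyl, C4, C5) and the side chain runs C1' (on C4) to C16'. The retrosynthesis cuts the acetate O–acyl bond and the C15'–O bond (from C15'–B), then C4–C1', then C14'–C15', then C11'–C12'.
2. Forward: a C11 alkenyl Grignard reagent and a C3 dihalide give the C1'–C14' chain, with a terminal alkene at C1'=C2' and a primary pinacol boronic ester at C14'. Lithiated ethyl carbamate then adds C15'–C16' by forming C14'–C15'. Oxidation and acetylation follow. Ring A is bought preformed as 3-methyltetronic acid and joined last by hydroboration and B-alkyl Suzuki–Miyaura coupling; no ring is closed anywhere in the route.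
3. Enabling feature: the only stereocentre, C15', is a methyl carbinol (C16' methyl, H, O) next to the unbranched C14' methylene. This is the pattern an α-lithiated O-ethyl carbamate leaves when it homologates a primary boronic ester. Ring A lies fourteen methylenes away.
4. Stereochemistry: (+)-sparteine-directed removal of one enantiotopic O–CH2 proton fixes C15'. Retention in C–B bond formation, inversion in the 1,2-shift and retention in C–B oxidation carry it to the (S)-acetate.
5. Ring A is attached after the organolithium step because its acidic C5 methylene and lactone carbonyl would not survive an α-oxyalkyllithium. The terminal alkene that stands in for it is inert there.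

Key step: step 4

Remark: (+)-sparteine is taken to act as the mirror image of (−)-sparteine, which removes the pro-S proton of O-alkyl carbamates; the pro-R proton is therefore removed here.

**Step 1**
Reactants: 1 11-bromoundec-1-ene; 2 1-bromo-3-chloropropane
Product: 4 14-chlorotetradec-1-ene, via undec-10-enylmagnesium bromide 3 (not isolated)
Conditions: Mg, THF, rt → 45 °C; then 2 (1.3 equiv), Li2CuCl4 (2 mol%), THF, −10 °C → rt
Reagents that add atoms: none
Why: Kochi-type copper-catalysed alkyl–alkyl cross-coupling of a primary Grignard reagent, in which the C–Br bond of 2 reacts far faster than its C–Cl bond, so the chloride survives as the handle for step 2 and the terminal alkene is untouched.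

**Step 2**
Reactants: 4 14-chlorotetradec-1-ene
Product: 6 4,4,5,5-tetramethyl-2-(tetradec-13-en-1-yl)-1,3,2-dioxaborolane, via tetradec-13-enylmagnesium chloride 5 (not isolated)
Conditions: Mg (I2, BrCH2CH2Br activation), THF, reflux; then i-PrOBpin, THF, −78 °C → rt; aq. NH4Cl
Reagents that add atoms: 2-isopropoxy-4,4,5,5-tetramethyl-1,3,2-dioxaborolane, CC(C)OB1OC(C)(C)C(C)(C)O1
Why: Grignard formation from the primary chloride followed by borylation with an alkoxyboronate (addition to boron, loss of magnesium isopropoxide), a standard route to primary alkyl pinacol boronic esters that leaves the remote alkene alone.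

**Step 3**
Reactants: 7 sodium ethoxide; 8 N,N-diisopropylcarbamoyl chloride
Product: 9 ethyl N,N-diisopropylcarbamate
Conditions: EtOH, 0 °C → reflux
Reagents that add atoms: none
Why: Nucleophilic acyl substitution of the carbamoyl chloride by ethoxide (O-carbamoylation), the usual preparation of O-alkyl N,N-diisopropylcarbamates.

**Step 4**
Reactants: 9 ethyl N,N-diisopropylcarbamate; 6 4,4,5,5-tetramethyl-2-(tetradec-13-en-1-yl)-1,3,2-dioxaborolane
Product: 12 (S)-4,4,5,5-tetramethyl-2-(hexadec-15-en-2-yl)-1,3,2-dioxaborolane, via lithiated carbamate 10 (not isolated), via lithium boronate complex 11 (not isolated)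
Conditions: 9 (1.3 equiv), (+)-sparteine (1.3 equiv), s-BuLi (1.25 equiv), Et2O, −78 °C, 5 h; then 6 (1.0 equiv), Et2O, −78 °C, 1 h; then MgBr2·OEt2 (1.5 equiv), −78 °C → reflux, 16 h
Reagents that add atoms: none
Why: s-BuLi complexed to (+)-sparteine removes the pro-R proton of the O–CH2 group of 9 (carbamate-directed, dipole-stabilised α-lithiation), and the configurationally stable (R)-organolithium 10 attacks the vacant boron orbital of 6 with retention at carbon to give boronate 11. On warming with MgBr2·OEt2 the C14' methylene migrates from boron to C15' anti-periplanar to the departing carbamate, a 1,2-metallate rearrangement with inversion at C15' that forms the C14'–C15' bond. The closest known reaction type is the lithiation–borylation homologation of primary pinacol boronic esters with sparteine-ligated lithiated primary alkyl carbamates, a reagent-controlled Matteson-type homologation. No ring is closed. The new stereocentre C15' is controlled by the chiral diamine alone, because retention followed by inversion is stereospecific and the substrate has no other stereogenic element. The step needs the carbanion to react only at boron and a carbon group rather than a pinacol oxygen to migrate: 6 carries nothing but an unactivated terminal alkene, s-BuLi is kept below the amount of 9 so that none is free to add to boron, and the unhindered primary migrating group with Lewis-acid assistance secures the carbon shift.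

**Step 5**
Reactants: 12 (S)-4,4,5,5-tetramethyl-2-(hexadec-15-en-2-yl)-1,3,2-dioxaborolane
Product: 13 (S)-hexadec-15-en-2-ol
Conditions: H2O2 (30% aq.), NaOH (2 M aq.), THF, 0 °C → rt
Reagents that add atoms: hydrogen peroxide, OO
Why: Stereoretentive oxidation of the C–B bond (hydroperoxide adds to boron and C15' migrates to oxygen with retention), so the (S) configuration passes into the alcohol while the terminal alkene is inert to alkaline peroxide.

**Step 6**
Reactants: 13 (S)-hexadec-15-en-2-ol
Product: 14 (S)-hexadec-15-en-2-yl acetate
Conditions: Ac2O, pyridine, DMAP (cat.), CH2Cl2, 0 °C → rt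
Reagents that add atoms: acetic anhydride, CC(=O)OC(C)=O
Why: DMAP-catalysed O-acylation of a secondary alcohol, which does not touch the C15'–O bond or the stereocentre.

**Step 7**
Reactants: 15 4-hydroxy-3-methylfuran-2(5H)-one (3-methyltetronic acid)
Product: 16 4-bromo-3-methylfuran-2(5H)-one
Conditions: (COBr)2, DMF, CH2Cl2, 0 °C → rt
Reagents that add atoms: oxalyl bromide, O=C(Br)C(Br)=O
Why: Vilsmeier-type deoxybromination of a vinylogous acid, in which the bromoiminium salt from DMF and oxalyl bromide activates the C4 enol oxygen and bromide replaces it by addition–elimination.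

**Step 8**
Reactants: 14 (S)-hexadec-15-en-2-yl acetate; 16 4-bromo-3-methylfuran-2(5H)-one
Product: 18 (S)-16-(4-methyl-5-oxo-2,5-dihydrofuran-3-yl)hexadecan-2-yl acetate (the target), via B-alkyl-9-BBN adduct 17 (not isolated)
Conditions: 9-BBN (1.2 equiv), THF, 0 °C → rt; then 16 (1.3 equiv), PdCl2(dppf) (5 mol%), AsPh3 (5 mol%), K3PO4 (3 M aq., 3 equiv), THF/DMF, rt → 45 °C
Reagents that add atoms: none
Why: Anti-Markovnikov hydroboration of the terminal alkene with 9-BBN followed by B-alkyl Suzuki–Miyaura coupling (oxidative addition of zerovalent palladium into the C4–Br bond of the β-bromo enoate, phosphate-assisted transfer of the primary alkyl group, reductive elimination) forms C4–C1' without touching C15' or the acetate.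

**Compound list**

1 | 11-bromoundec-1-ene | C=CCCCCCCCCCBr | starting material
2 | 1-bromo-3-chloropropane | ClCCCBr | starting material
3 | undec-10-en-1-ylmagnesium bromide (formed in the flask) | C=CCCCCCCCCC[Mg]Br | intermediate
4 | 14-chlorotetradec-1-ene | C=CCCCCCCCCCCCCCl | intermediate
5 | tetradec-13-en-1-ylmagnesium chloride (formed in the flask) | C=CCCCCCCCCCCCC[Mg]Cl | intermediate
6 | 4,4,5,5-tetramethyl-2-(tetradec-13-en-1-yl)-1,3,2-dioxaborolane | C=CCCCCCCCCCCCCB1OC(C)(C)C(C)(C)O1 | intermediate
7 | sodium ethoxide | CC[O-].[Na+] | starting material
8 | N,N-diisopropylcarbamoyl chloride | CC(C)N(C(C)C)C(Cl)=O | starting material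
9 | ethyl N,N-diisopropylcarbamate | CCOC(=O)N(C(C)C)C(C)C | intermediate
10 | (R)-1-lithioethyl N,N-diisopropylcarbamate, present as its (+)-sparteine complex (diamine not drawn; formed in the flask) | C[C@@H]([Li])OC(=O)N(C(C)C)C(C)C | intermediate
11 | lithium boronate complex: (R)-1-(N,N-diisopropylcarbamoyloxy)ethyl and tetradec-13-enyl on the pinacolato boron (formed in the flask) | C[C@@H]([B-]1(CCCCCCCCCCCCC=C)OC(C)(C)C(C)(C)O1)OC(=O)N(C(C)C)C(C)C.[Li+] | intermediate
12 | (S)-4,4,5,5-tetramethyl-2-(hexadec-15-en-2-yl)-1,3,2-dioxaborolane | C[C@H](B1OC(C)(C)C(C)(C)O1)CCCCCCCCCCCCC=C | intermediate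
13 | (S)-hexadec-15-en-2-ol | C[C@H](O)CCCCCCCCCCCCC=C | intermediate
14 | (S)-hexadec-15-en-2-yl acetate | CC(=O)O[C@@H](C)CCCCCCCCCCCCC=C | intermediate
15 | 4-hydroxy-3-methylfuran-2(5H)-one (3-methyltetronic acid) | CC1=C(O)COC1=O | starting material
16 | 4-bromo-3-methylfuran-2(5H)-one | CC1=C(Br)COC1=O | intermediate
17 | (S)-16-(9-borabicyclo[3.3.1]nonan-9-yl)hexadecan-2-yl acetate (formed in the flask) | CC(=O)O[C@@H](C)CCCCCCCCCCCCCCB1C2CCCC1CCC2 | intermediate
18 | (S)-16-(4-methyl-5-oxo-2,5-dihydrofuran-3-yl)hexadecan-2-yl acetate, i.e. 4-[(15S)-15-acetoxyhexadecyl]-3-methylfuran-2(5H)-one | CC(=O)O[C@@H](C)CCCCCCCCCCCCCCC1=C(C)C(=O)OC1 | target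

**Step count and risks**

Total step count: 8. Longest linear sequence: 6 steps (steps 1, 2, 4, 5, 6, 8).

Steps most likely to fail:

Step 4. The deprotonation of 9 may be incomplete or not selective enough between the two enantiotopic protons, or the 1,2-shift in boronate 11 may be slow enough for the complex to dissociate. Either would lower conversion or enantiomeric purity at C15'. The fallback sets out from chloride 4 and comes back at alcohol 13. Grignard reagent 5, made as in step 2, would be acylated with N-methoxy-N-methylacetamide in THF at 0 °C to give hexadec-15-en-2-one F1. The ketone would then be reduced with an (S)-selective alcohol dehydrogenase (NADH recycled with propan-2-ol, buffer with co-solvent) to give 13. The stereocentre then comes from enzymatic hydride delivery to one carbonyl face and not from the diamine.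

Step 8. Aqueous base may hydrolyse the vinylogous acyl bromide of 16, or β-hydride elimination and protodeboronation of the alkylborane may outrun transmetalation. The fallback sets out from acetate 14 and comes back at target 18. Radical anti-Markovnikov addition of HBr (AIBN, hexane, 0 °C) would give (S)-16-bromohexadecan-2-yl acetate F2. Zinc insertion (Zn dust, LiCl, THF, 50 °C) would give (S)-(15-acetoxyhexadecyl)zinc bromide F3. Negishi coupling of F3 with 16 (PdCl2(dppf), THF, rt) would then form C4–C1' without any base.

Step 2. Magnesium insertion into the long-chain primary C–Cl bond may be sluggish, and Wurtz-type homocoupling may consume the chloride. The fallback sets out from chloride 4 and comes back at boronic ester 6. Finkelstein exchange (NaI, acetone, reflux) would give 14-iodotetradec-1-ene F4. The iodide would then be borylated with bis(pinacolato)diboron under CuI/PPh3 catalysis with LiOMe in DMF at rt, a route that avoids any organomagnesium species.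

**Further compounds**

F1 | step 4 | hexadec-15-en-2-one | CC(=O)CCCCCCCCCCCCC=C
F2 | step 8 | (S)-16-bromohexadecan-2-yl acetate | CC(=O)O[C@@H](C)CCCCCCCCCCCCCCBr
F3 | step 8 | (S)-(15-acetoxyhexadecyl)zinc bromide | CC(=O)O[C@@H](C)CCCCCCCCCCCCCC[Zn]Br
F4 | step 2 | 14-iodotetradec-1-ene | C=CCCCCCCCCCCCCI
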